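## Retrosynthetic overview

1. Target ⇒ its tri-O-benzyl ether (benzyl on the flavanone 4'-O and the flavone 5-O and 7-O), cleaved last by neutral hydrogenolysis.
2. Flavanone ring C: O1–C2 bond ⇒ a free 2',6'-dihydroxychalcone. This C–O bond is closed late by a catalytic enantioselective oxa-Michael addition that sets (2S).
3. Chalcone Cα=Cβ ⇒ 2',6'-dihydroxy-4'-methoxyacetophenone + a diaryl-ether aldehyde (Claisen–Schmidt).
4. Diaryl ether C–O bond ⇒ 4-(benzyloxy)-3-hydroxybenzaldehyde + 4'-bromo-5,7-bis(benzyloxy)flavone (Ullmann).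
5. Flavone ring C ⇒ phloroglucinol + ethyl 4-bromobenzoylacetate (thermal condensation). Ring order: flavone pyranone ring first, flavanone pyranone ring last.

Assumption: the stereocentre written [C@H] (C2 of the chromanone) is (S), as in natural flavanones; compounds 1, 2, 6 and 8 and the squaramide catalyst are taken as catalogue chemicals.

## Route

Step 1
Reactants: 1 phloroglucinol (benzene-1,3,5-triol); 2 ethyl 3-(4-bromophenyl)-3-oxopropanoate
Product: 4 2-(4-bromophenyl)-5,7-dihydroxy-4H-chromen-4-one, via open-chain 1,3-diketone 3 (not isolated)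
Conditions: neat melt, 2 (2 equiv), 240 °C, Ar, 30 min (microwave or sand bath); triturate with Et2O, recrystallise from EtOH
Reagents that add atoms: none
Why: Thermal Mentzer/Simonis-type flavone synthesis: above 200 °C the β-keto ester C-acylates the very electron-rich phloroglucinol with loss of ethanol to give diketone 3, which cyclodehydrates (Baker–Venkataraman-type closure) to the chromone; without acid the flavone, not the Pechmann coumarin, forms, and the aryl bromide is inert.

Step 2
Reactants: 4 2-(4-bromophenyl)-5,7-dihydroxy-4H-chromen-4-one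
Product: 5 5,7-bis(benzyloxy)-2-(4-bromophenyl)-4H-chromen-4-one
Conditions: BnBr (3 equiv), K2CO3 (4 equiv), n-Bu4NI (10 mol%), DMF, 80 °C, 12 h
Reagents that add atoms: benzyl bromide, BrCc1ccccc1
Why: Williamson ether synthesis; the acidic 7-OH alkylates fast and the chelated 5-OH follows with excess BnBr, iodide catalysis and heat, and benzyl is chosen because it is later removed by neutral hydrogenolysis that cannot racemise a flavanone.

Step 3
Reactants: 5 5,7-bis(benzyloxy)-2-(4-bromophenyl)-4H-chromen-4-one; 6 4-(benzyloxy)-3-hydroxybenzaldehyde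
Product: 7 4-(benzyloxy)-3-{4-[5,7-bis(benzyloxy)-4-oxo-4H-chromen-2-yl]phenoxy}benzaldehyde
Conditions: 6 (1.5 equiv), CuI (10 mol%), N,N-dimethylglycine·HCl (30 mol%), Cs2CO3 (2.5 equiv), 1,4-dioxane, 100 °C, 24 h
Reagents that add atoms: none
Why: Ligand-accelerated Ullmann diaryl ether synthesis (C–O bond): the bromide is activated by the para chromone (vinylogous acyl) group, 6 has a single free OH so the catechol regiochemistry (aryl on O-3, benzyl on O-4) is fixed by the starting material, and the non-enolisable aldehyde, the benzyl ethers and the flavone tolerate carbonate in dioxane.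

Step 4
Reactants: 7 4-(benzyloxy)-3-{4-[5,7-bis(benzyloxy)-4-oxo-4H-chromen-2-yl]phenoxy}benzaldehyde; 8 1-(2,6-dihydroxy-4-methoxyphenyl)ethan-1-one (2',6'-dihydroxy-4'-methoxyacetophenone)
Product: 9 (2E)-3-[4-(benzyloxy)-3-{4-[5,7-bis(benzyloxy)-4-oxo-4H-chromen-2-yl]phenoxy}phenyl]-1-(2,6-dihydroxy-4-methoxyphenyl)prop-2-en-1-one
Conditions: 8 (1.5 equiv), KOH (40% aq., 10 equiv), EtOH/THF 1:1, 0 °C → rt, 36 h, N2, dark; then ice/1 M HCl to pH 4; crystallise cold (no silica, no heating)
Reagents that add atoms: none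
Why: Claisen–Schmidt (crossed aldol) condensation: only 8 can enolise and only 7 is an aldehyde, E1cB dehydration gives the E-enone, and in strong base the 2',6'-dihydroxychalcone stays ring-open as its phenoxide, so cold acidification delivers 9 before any racemic ring closure.

Step 5
Reactants: 9 (2E)-3-[4-(benzyloxy)-3-{4-[5,7-bis(benzyloxy)-4-oxo-4H-chromen-2-yl]phenoxy}phenyl]-1-(2,6-dihydroxy-4-methoxyphenyl)prop-2-en-1-one
Product: 10 (2S)-2-[4-(benzyloxy)-3-{4-[5,7-bis(benzyloxy)-4-oxo-4H-chromen-2-yl]phenoxy}phenyl]-5-hydroxy-7-methoxy-2,3-dihydro-4H-chromen-4-one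
Conditions: 3-{[3,5-bis(trifluoromethyl)phenyl]amino}-4-[(6'-methoxycinchonan-9-yl)amino]cyclobut-3-ene-1,2-dione (quinine- or quinidine-derived 9-epi squaramide, C32H28F6N4O3, 10 mol%, the pseudo-enantiomer that gives the (2S)-flavanone), toluene/CH2Cl2 4:1, 4 Å MS, −30 °C, 48 h, dark; then AcOH quench, short silica plug, recrystallise
Reagents that add atoms: none
Why: Proposed new method: catalyst-controlled enantioselective 6-endo-trig oxa-Michael cyclisation of a free 2',6'-dihydroxychalcone, a substrate class for which no highly enantioselective small-molecule ring closure is established; the quinuclidine nitrogen acts as general base on one of the two equivalent phenolic OH groups while the squaramide NH pair, helped by the internal hydrogen bond from the second OH, stabilises the developing enolate oxygen (an oxyanion-hole arrangement like that of chalcone isomerase), so with the appropriate pseudo-enantiomer the phenoxide oxygen is delivered to the Si face of C-β (priorities aryl > C-α > H) and C2 is set as (S) in the C–O bond-forming step, after which the quinuclidinium protonates C3; because the remaining 5-OH···O=C4 hydrogen bond places the chalcone–flavanone equilibrium far on the flavanone side, the retro-oxa-Michael racemisation path is much slower than closure at −30 °C and kinetic selectivity survives if the catalyst is quenched at full conversion; the closest known reaction type is the cinchona thiourea- or squaramide-catalysed intramolecular oxa-Michael addition of phenols to enones (chroman synthesis, low-ee closure of simple 2'-hydroxychalcones, high-ee closure of activated alkylidene β-keto esters); the sense of induction is checked on the first run by circular dichroism and chiral HPLC, and that run settles the choice of squaramide.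

Step 6
Reactants: 10 (2S)-2-[4-(benzyloxy)-3-{4-[5,7-bis(benzyloxy)-4-oxo-4H-chromen-2-yl]phenoxy}phenyl]-5-hydroxy-7-methoxy-2,3-dihydro-4H-chromen-4-one
Product: 11 (2S)-2-{3-[4-(5,7-dihydroxy-4-oxo-4H-chromen-2-yl)phenoxy]-4-hydroxyphenyl}-5-hydroxy-7-methoxy-2,3-dihydro-4H-chromen-4-one (CNP0145819.1)
Conditions: H2 (1 atm), 10% Pd/C, THF/EtOAc 1:1, rt, stop after 3 equiv H2 uptake (4–8 h); filter; Sephadex LH-20 (MeOH)
Reagents that add atoms: none
Why: Hydrogenolysis of the three benzyl ethers over palladium; at 1 atm and room temperature the flavone C2=C3 bond, both ketones and the benzylic C2–O1 bond react much more slowly than O-benzyl groups, and the base-free medium keeps the (2S) centre intact although it now carries a para-hydroxyphenyl group that would promote ring opening in base.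

## Compound list

1 | phloroglucinol (benzene-1,3,5-triol) | Oc1cc(O)cc(O)c1 | starting material
2 | ethyl 3-(4-bromophenyl)-3-oxopropanoate | CCOC(=O)CC(=O)c1ccc(Br)cc1 | starting material
3 | 1-(4-bromophenyl)-3-(2,4,6-trihydroxyphenyl)propane-1,3-dione (open-chain 1,3-diketone) | O=C(CC(=O)c1ccc(Br)cc1)c1c(O)cc(O)cc1O | intermediate
4 | 2-(4-bromophenyl)-5,7-dihydroxy-4H-chromen-4-one | O=c1cc(-c2ccc(Br)cc2)oc2cc(O)cc(O)c12 | intermediate
5 | 5,7-bis(benzyloxy)-2-(4-bromophenyl)-4H-chromen-4-one | O=c1cc(-c2ccc(Br)cc2)oc2cc(OCc3ccccc3)cc(OCc3ccccc3)c12 | intermediate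
6 | 4-(benzyloxy)-3-hydroxybenzaldehyde | O=Cc1ccc(OCc2ccccc2)c(O)c1 | starting material
7 | 4-(benzyloxy)-3-{4-[5,7-bis(benzyloxy)-4-oxo-4H-chromen-2-yl]phenoxy}benzaldehyde | O=Cc1ccc(OCc2ccccc2)c(Oc2ccc(-c3cc(=O)c4c(OCc5ccccc5)cc(OCc5ccccc5)cc4o3)cc2)c1 | intermediate
8 | 1-(2,6-dihydroxy-4-methoxyphenyl)ethan-1-one | CC(=O)c1c(O)cc(OC)cc1O | starting material
9 | (2E)-3-[4-(benzyloxy)-3-{4-[5,7-bis(benzyloxy)-4-oxo-4H-chromen-2-yl]phenoxy}phenyl]-1-(2,6-dihydroxy-4-methoxyphenyl)prop-2-en-1-one | COc1cc(O)c(C(=O)/C=C/c2ccc(OCc3ccccc3)c(Oc3ccc(-c4cc(=O)c5c(OCc6ccccc6)cc(OCc6ccccc6)cc5o4)cc3)c2)c(O)c1 | intermediate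
10 | (2S)-2-[4-(benzyloxy)-3-{4-[5,7-bis(benzyloxy)-4-oxo-4H-chromen-2-yl]phenoxy}phenyl]-5-hydroxy-7-methoxy-2,3-dihydro-4H-chromen-4-one | COc1cc(O)c2c(c1)O[C@H](c1ccc(OCc3ccccc3)c(Oc3ccc(-c4cc(=O)c5c(OCc6ccccc6)cc(OCc6ccccc6)cc5o4)cc3)c1)CC2=O | intermediate
11 | (2S)-2-{3-[4-(5,7-dihydroxy-4-oxo-4H-chromen-2-yl)phenoxy]-4-hydroxyphenyl}-5-hydroxy-7-methoxy-2,3-dihydro-4H-chromen-4-one | COc1cc(O)c2c(c1)O[C@H](c1ccc(O)c(Oc3ccc(-c4cc(=O)c5c(O)cc(O)cc5o4)cc3)c1)CC2=O | target

## Step count and risk

Total steps: 6. Longest linear sequence: 6 steps (1 + 2 → 4 → 5 → 7 → 9 → 10 → 11).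

Most likely to fail:

**Step 5 (the new enantioselective ring closure).** Selectivity may be low, or background closure may erode it. The fallback sets out from 9 and comes back at 10, using known chemistry. Chalcone 9 is heated with NaOAc in EtOH/THF at reflux, the classical base-mediated chalcone–flavanone isomerisation, to give racemic 2-[4-(benzyloxy)-3-{4-[5,7-bis(benzyloxy)-4-oxo-4H-chromen-2-yl]phenoxy}phenyl]-5-hydroxy-7-methoxy-2,3-dihydro-4H-chromen-4-one F1. Preparative HPLC on an amylose tris(3,5-dimethylphenylcarbamate) phase then separates 10 from its (2R) enantiomer F2. F2 is returned to the NaOAc equilibration, where it racemises by ring opening and reclosure, and is recycled.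

**Step 4 (Claisen–Schmidt with the unprotected dihydroxyacetophenone next to a hydroxide-sensitive flavone).** The dianion of 8 is sluggish, and hydroxide may open the flavone over the long reaction time. The fallback sets out from 8 and comes back at 9. MOMCl and i-Pr2NEt in CH2Cl2 (0 °C → rt) protect the non-chelated hydroxyl to give 1-[2-hydroxy-4-methoxy-6-(methoxymethoxy)phenyl]ethan-1-one F3. A hydroxide-free condensation of F3 with 7 (NaH, THF/DMF, 0 °C → rt) gives the MOM-protected chalcone (2E)-3-[4-(benzyloxy)-3-{4-[5,7-bis(benzyloxy)-4-oxo-4H-chromen-2-yl]phenoxy}phenyl]-1-[2-hydroxy-4-methoxy-6-(methoxymethoxy)phenyl]prop-2-en-1-one F4. Mild acetal cleavage (3 M HCl in MeOH/THF, rt, monitored to avoid ring closure) then gives 9.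

**Step 3 (Ullmann coupling of an ortho-alkoxy, aldehyde-bearing phenol).** Conversion may stall or the bromide may be reduced. The fallback sets out from 5 and comes back at 7. Miyaura borylation (B2pin2, PdCl2(dppf), KOAc, dioxane, 90 °C) gives 5,7-bis(benzyloxy)-2-[4-(4,4,5,5-tetramethyl-1,3,2-dioxaborolan-2-yl)phenyl]-4H-chromen-4-one F5. Chan–Lam–Evans oxidative C–O coupling of F5 with 6 (Cu(OAc)2, pyridine, B(OH)3, 4 Å MS, MeCN, air, 60 °C) gives 7 without strong base or high temperature.

## Further compounds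

F1 | step 5 | racemic 2-[4-(benzyloxy)-3-{4-[5,7-bis(benzyloxy)-4-oxo-4H-chromen-2-yl]phenoxy}phenyl]-5-hydroxy-7-methoxy-2,3-dihydro-4H-chromen-4-one | COc1cc(O)c2c(c1)OC(c1ccc(OCc3ccccc3)c(Oc3ccc(-c4cc(=O)c5c(OCc6ccccc6)cc(OCc6ccccc6)cc5o4)cc3)c1)CC2=O
F2 | step 5 | (2R)-2-[4-(benzyloxy)-3-{4-[5,7-bis(benzyloxy)-4-oxo-4H-chromen-2-yl]phenoxy}phenyl]-5-hydroxy-7-methoxy-2,3-dihydro-4H-chromen-4-one | COc1cc(O)c2c(c1)O[C@@H](c1ccc(OCc3ccccc3)c(Oc3ccc(-c4cc(=O)c5c(OCc6ccccc6)cc(OCc6ccccc6)cc5o4)cc3)c1)CC2=O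
F3 | step 4 | 1-[2-hydroxy-4-methoxy-6-(methoxymethoxy)phenyl]ethan-1-one | CC(=O)c1c(O)cc(OC)cc1OCOC
F4 | step 4 | (2E)-3-[4-(benzyloxy)-3-{4-[5,7-bis(benzyloxy)-4-oxo-4H-chromen-2-yl]phenoxy}phenyl]-1-[2-hydroxy-4-methoxy-6-(methoxymethoxy)phenyl]prop-2-en-1-one | COCOc1cc(OC)cc(O)c1C(=O)/C=C/c1ccc(OCc2ccccc2)c(Oc2ccc(-c3cc(=O)c4c(OCc5ccccc5)cc(OCc5ccccc5)cc4o3)cc2)c1
F5 | step 3 | 5,7-bis(benzyloxy)-2-[4-(4,4,5,5-tetramethyl-1,3,2-dioxaborolan-2-yl)phenyl]-4H-chromen-4-one | O=c1cc(-c2ccc(B3OC(C)(C)C(C)(C)O3)cc2)oc2cc(OCc3ccccc3)cc(OCc3ccccc3)c12
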